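A neighbour of this flask holds less second reagent, and it set two of us arguing over what a charge is worth as a level.

substrate 0.015 M; partner 0.0195 M (fed, over 15 s); second reagent 0.0150 M; third reagent 0.0150 M; capture agent 4.50 mM; time 1.0 h

    substrate + partner → intermediate A (k1 = 0.45 L mol⁻¹ s⁻¹)
    second reagent + intermediate A → intermediate B (k2 = 0.79 L mol⁻¹ s⁻¹)
    third reagent + intermediate B → target (k3 = 0.46 L mol⁻¹ s⁻¹)
    substrate + second reagent → side product A (k4 = 0.66 L mol⁻¹ s⁻¹)
    target → over-reaction product (k5 = 0.0082 s⁻¹)
    intermediate A → side product B (k6 = 0.0074 s⁻¹)
    intermediate A + capture agent → trapped intermediate (k7 = 0.28 L mol⁻¹ s⁻¹)

1. how much side product A there is at 1.0 h, in percent of the substrate charged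
2. how much side product B there is at 1.0 h, in percent of the substrate charged

Substrate goes two ways: with partner to intermediate A, or with second reagent to side product A. Intermediate A then goes three ways. The dose of 15 s is shorter than the substrate's lifetime of 53.5 s at charged levels, so we both pass over it.

The first of us freezes each reagent at its charge, which makes the substrate's decay pseudo-first-order. The share going to side product A is then its rate over the sum of the two substrate rates, 53.0%. The share of intermediate A going to side product B is its first-order constant over the sum of the three loss rates, 36.1%. Together these put side product B at 17.0%.

The second of us objects. The second reagent is charged at the substrate's own level, so at the first share the step to side product A takes 53.0% of its charge. I side with this view and reckon it so. When half the substrate has gone, the first share, counting the substrate's two steps and leaving out the step to intermediate B, puts second reagent at 11.0 mM and partner at 16.0 mM. The mid-course share σ is the share to side product A with the reagents frozen at those levels: 50.3%. Intermediate A is then reckoned with second reagent at its charge less σ times the substrate charge, 7.46 mM, again leaving out the step to intermediate B. That sends 50.9% of it to side product B, or 25.3% of the substrate.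

The forecast came down on the second side with 49.9% and 27%, its side product B higher than mine, and it wrote: “The side reaction takes slightly more than half at first”.

The flask gives 50.0% of side product A against σ of 50.3%, and 26.0% of side product B against my 25.3%. At 0.0158 h the step to side product A was using second reagent 2.3 times as fast as the step to intermediate B, and the flask ended with 30.1% of that reagent's charge. The charged view belongs to a flask whose reagents stay near their charge while the substrate goes.

In the neighbour with 0.0090 M of second reagent, the charged share 40.4% gives mid-course levels of 5.97 mM of second reagent and 15.0 mM of partner. So σ is 36.8%, and side product B comes to 41.0%. That neighbour gives 34.8% of side product A and 43.5% of side product B.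

The rate constants were chosen freely; what happens was integrated by code.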